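**Plan**
- Cuts: first the bond from ring A (guaiacyl) carbon C1' to the benzylic CH2 on lactone C3, giving boronic acid 9 and the (R)-3-methylene lactone 8. Then the exocyclic C3=CH2 (formaldehyde), the C5–O side of the lactone (ester reduction and lactonisation), the C4–H and benzylic C–H pair (hydrogenation), and the ring B–CH=C bond (Stobbe condensation).
- Enabling feature: the ring A benzylic CH2 stands β to the lactone carbonyl (O=C2–C3–CH2). At the alkene level C3=CH2 it is therefore the electrophilic end of an exocyclic acrylate. C3 is also the only acidic stereocentre and sits next to the fixed C4.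
- Forward order: the chain is joined to ring B (step 1), C4 is set (step 2), the lactone ring is closed (step 3), C3 is raised to the alkene level (step 4), and ring A is joined with its phenol free (step 5). No protecting group is used.
- Stereochemistry: C4 (R) comes from catalyst control in the hydrogenation. C3 (R) comes from substrate control by C4, through protonation and in-flask equilibration to the trans lactone.

Key step: step 5

Assumption: the (S,S)-ligand is taken to give the (R)-succinate, by analogy with the facial sense known for related itaconate half-esters and enamides; if the sense proves opposite, the equally available (R,R)-ligand is used.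

**Step 1**
Reactants: 1 3,4,5-trimethoxybenzaldehyde; 2 dimethyl succinate
Product: 3 (E)-3-(methoxycarbonyl)-4-(3,4,5-trimethoxyphenyl)but-3-enoic acid
Conditions: NaOMe (1.5 equiv), MeOH, reflux; then aq. HCl
Reagents that add atoms: none
Why: Stobbe condensation, in which the succinate enolate adds to the aldehyde, the aldolate lactonises onto the distal ester and E1cB ring opening should give the half-ester with the free acid on the chain end that becomes the lactone carbonyl and the aryl group trans to CO2Me; no stereocentre is made.

**Step 2**
Reactants: 3 (E)-3-(methoxycarbonyl)-4-(3,4,5-trimethoxyphenyl)but-3-enoic acid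
Product: 4 (R)-3-(methoxycarbonyl)-4-(3,4,5-trimethoxyphenyl)butanoic acid
Conditions: H2 (5 bar), [Rh(cod)((S,S)-Et-DuPHOS)]BF4 (0.5 mol%), NaOMe (10 mol%), MeOH, 25 °C
Reagents that add atoms: none
Why: Asymmetric hydrogenation of a Stobbe-type itaconate half-ester, a well-precedented substrate class for cationic bisphospholane complexes of monovalent rhodium, in which carboxylate and alkene chelate the metal and the C2-symmetric ligand opens only one alkene face to H2, setting the future C4 as (R).

**Step 3**
Reactants: 4 (R)-3-(methoxycarbonyl)-4-(3,4,5-trimethoxyphenyl)butanoic acid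
Product: 6 (R)-4-(3,4,5-trimethoxybenzyl)dihydrofuran-2(3H)-one, via hydroxy acid 5 (not isolated)
Conditions: KOH (1.0 equiv), EtOH, 0 °C; CaCl2, NaBH4, EtOH, −10 °C to rt; then 3 M HCl, rt
Reagents that add atoms: none
Why: Chemoselective ester reduction with Ca(BH4)2, in which the carboxylate salt is inert to borohydride while the methyl ester goes to the primary alcohol, and acidification should close the five-membered lactone without touching the stereocentre.

**Step 4**
Reactants: 6 (R)-4-(3,4,5-trimethoxybenzyl)dihydrofuran-2(3H)-one
Product: 8 (R)-3-methylene-4-(3,4,5-trimethoxybenzyl)dihydrofuran-2(3H)-one, via sodium hydroxymethylene enolate 7 (not isolated)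
Conditions: NaH (1.05 equiv), HCO2Et (3 equiv), THF, 0 °C to rt; volatiles stripped; paraformaldehyde (5 equiv), THF, reflux
Reagents that add atoms: paraformaldehyde as formaldehyde, C=O (the new =CH2 of 8); ethyl formate, CCOC=O, and sodium hydride, [Na+].[H-] (formyl carbon, its oxygen and the sodium of 7 only)
Why: Claisen-type α-formylation followed by deformylative methylenation, in which enolate 7 is hydroxymethylated at C3, the new alkoxide takes over the formyl group and formate leaves by E1cB elimination, while C4 bears no acidic hydrogen in 6 and 7 and should be kept.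

**Step 5**
Reactants: 8 (R)-3-methylene-4-(3,4,5-trimethoxybenzyl)dihydrofuran-2(3H)-one; 9 (4-hydroxy-3-methoxyphenyl)boronic acid
Product: 11 (3R,4R)-3-(4-hydroxy-3-methoxybenzyl)-4-(3,4,5-trimethoxybenzyl)dihydrofuran-2(3H)-one, via cis C3-epimer 10 (not isolated)
Conditions: 9 (2 equiv, in portions), [Rh(cod)OH]2 (2.5 mol%), 1,4-dioxane/H2O 10:1, 50 °C; then phase cut (EtOAc/brine), solvent swap to toluene, DBU (3 equiv), 90 °C; 1 M HCl wash
Reagents that add atoms: none
Why: Transmetalation of 9 to the hydroxo complex of monovalent rhodium gives an aryl–rhodium species that carbometalates the unhindered exocyclic alkene of 8 (aryl to CH2, rhodium to C3), and water hydrolyses the resulting oxa-π-allyl rhodium enolate, placing H on C3 and returning Rh–OH. The closest known reaction type is the Hayashi–Miyaura 1,4-addition in its conjugate addition/protonation form, established for 2-substituted acrylates, itaconates and α-methylene lactones. No ring is closed and the lactone is left intact. C3 is the only new stereocentre and is controlled by C4: proton delivery anti to the C4 benzyl arm should give much cis epimer 10 kinetically, but C3–H is the only acidic C–H at a stereocentre, so DBU equilibrates 10 through the lactone enolate to the more stable trans lactone 11 with the two benzyl arms on opposite faces, while C4 is no longer allylic and cannot epimerise. The step needs C-arylation rather than oxa-Michael addition of the free phenol, and enolate protonation rather than β-hydride elimination (to a benzylidene lactone or to the endocyclic butenolide that would erase C4); the base-free, water-rich medium secures both, because the phenol stays un-ionised and enolate hydrolysis is fast. The site on ring A is fixed by the boron atom para to OH, which avoids the ortho/para problem of a Friedel–Crafts alkylation of guaiacol.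

**Compound list**
1 | 3,4,5-trimethoxybenzaldehyde | COc1cc(C=O)cc(OC)c1OC | starting material
2 | dimethyl succinate | COC(=O)CCC(=O)OC | starting material
3 | (E)-3-(methoxycarbonyl)-4-(3,4,5-trimethoxyphenyl)but-3-enoic acid | COC(=O)/C(CC(=O)O)=C/c1cc(OC)c(OC)c(OC)c1 | intermediate
4 | (R)-3-(methoxycarbonyl)-4-(3,4,5-trimethoxyphenyl)butanoic acid | COC(=O)[C@@H](CC(=O)O)Cc1cc(OC)c(OC)c(OC)c1 | intermediate
5 | (R)-3-(hydroxymethyl)-4-(3,4,5-trimethoxyphenyl)butanoic acid | OC[C@@H](CC(=O)O)Cc1cc(OC)c(OC)c(OC)c1 | intermediate
6 | (R)-4-(3,4,5-trimethoxybenzyl)dihydrofuran-2(3H)-one | C1C(=O)OC[C@@H]1Cc2cc(OC)c(OC)c(OC)c2 | intermediate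
7 | sodium [(4R)-2-oxo-4-(3,4,5-trimethoxybenzyl)dihydrofuran-3(2H)-ylidene]methanolate | [Na+].[O-]C=C1C(=O)OC[C@@H]1Cc2cc(OC)c(OC)c(OC)c2 | intermediate
8 | (R)-3-methylene-4-(3,4,5-trimethoxybenzyl)dihydrofuran-2(3H)-one | C=C1C(=O)OC[C@@H]1Cc2cc(OC)c(OC)c(OC)c2 | intermediate
9 | (4-hydroxy-3-methoxyphenyl)boronic acid | COc1cc(B(O)O)ccc1O | starting material
10 | (3S,4R)-3-(4-hydroxy-3-methoxybenzyl)-4-(3,4,5-trimethoxybenzyl)dihydrofuran-2(3H)-one (cis) | COc1cc(C[C@@H]2C(=O)OC[C@@H]2Cc2cc(OC)c(OC)c(OC)c2)ccc1O | intermediate
11 | (3R,4R)-3-(4-hydroxy-3-methoxybenzyl)-4-(3,4,5-trimethoxybenzyl)dihydrofuran-2(3H)-one (trans) | COc1cc(C[C@H]2C(=O)OC[C@@H]2Cc2cc(OC)c(OC)c(OC)c2)ccc1O | target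

Total step count: 5. Longest linear sequence: 5 steps (1 or 2 to 11).

**Steps most likely to fail**

Step 5.
- What may go wrong: protodeboronation of the electron-rich boronic acid may outrun transmetalation. A rhodium hydride may move the exocyclic alkene into the ring and erase C4. β-Hydride elimination may compete with enolate hydrolysis. The base equilibration may stop short of a useful trans preference.
- Fallback: it sets out from 6 and comes back at 11, and it sets C3 kinetically by enolate alkylation instead of by protonation. Lactone 6 is deprotonated with LiN(SiMe3)2 in THF at −78 °C. It is then alkylated with 4-(benzyloxy)-3-methoxybenzyl bromide, which should approach anti to the C4 arm and give the trans ether (3R,4R)-3-[4-(benzyloxy)-3-methoxybenzyl]-4-(3,4,5-trimethoxybenzyl)dihydrofuran-2(3H)-one F1. Hydrogenolysis (H2, Pd/C, EtOAc/EtOH, rt) then frees the phenol to give 11.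

Step 4.
- What may go wrong: formyl transfer and loss of formate may be slow. Residual alkoxide may drive the new alkene into the endocyclic position, or it may start anionic oligomerisation of the acrylate unit.
- Fallback: it sets out from 6 and comes back at 8 by a Mannich and Hofmann-type elimination sequence. Lactone 6 is treated with LiN(i-Pr)2 in THF at −78 °C and then with dimethylmethyleneammonium iodide (Eschenmoser's salt). This gives the Mannich base (3S,4R)-3-[(dimethylamino)methyl]-4-(3,4,5-trimethoxybenzyl)dihydrofuran-2(3H)-one F2. MeI in MeOH converts it to {[(3S,4R)-2-oxo-4-(3,4,5-trimethoxybenzyl)tetrahydrofuran-3-yl]methyl}trimethylammonium iodide F3. Aqueous NaHCO3/CH2Cl2 at rt eliminates trimethylamine and gives 8 under conditions too mild to touch C4.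

Step 3.
- What may go wrong: the hydride may fail to discriminate between carboxylate and ester. Enolisation of the ester α-C–H in basic ethanol may erode the enantiomeric purity.
- Fallback: it sets out from 4 and comes back at 6, and it tells the two carbonyl groups apart by ester bulk rather than by salt formation. Acid 4 is esterified with tert-butyl 2,2,2-trichloroacetimidate (cat. BF3·OEt2, CH2Cl2/cyclohexane, rt) to give 4-tert-butyl 1-methyl (R)-2-(3,4,5-trimethoxybenzyl)succinate F4. LiBH4 in THF at 0 °C reduces only the methyl ester and gives tert-butyl (R)-3-(hydroxymethyl)-4-(3,4,5-trimethoxyphenyl)butanoate F5. CF3CO2H in CH2Cl2 at rt cleaves the tert-butyl ester and closes the lactone 6.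

**Further compounds**
F1 | step 5 | (3R,4R)-3-[4-(benzyloxy)-3-methoxybenzyl]-4-(3,4,5-trimethoxybenzyl)dihydrofuran-2(3H)-one | COc1cc(C[C@H]2C(=O)OC[C@@H]2Cc2cc(OC)c(OC)c(OC)c2)ccc1OCc1ccccc1
F2 | step 4 | (3S,4R)-3-[(dimethylamino)methyl]-4-(3,4,5-trimethoxybenzyl)dihydrofuran-2(3H)-one | CN(C)C[C@H]1C(=O)OC[C@@H]1Cc2cc(OC)c(OC)c(OC)c2
F3 | step 4 | {[(3S,4R)-2-oxo-4-(3,4,5-trimethoxybenzyl)tetrahydrofuran-3-yl]methyl}trimethylammonium iodide | C[N+](C)(C)C[C@H]1C(=O)OC[C@@H]1Cc2cc(OC)c(OC)c(OC)c2.[I-]
F4 | step 3 | 4-tert-butyl 1-methyl (R)-2-(3,4,5-trimethoxybenzyl)succinate | COC(=O)[C@@H](CC(=O)OC(C)(C)C)Cc1cc(OC)c(OC)c(OC)c1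
F5 | step 3 | tert-butyl (R)-3-(hydroxymethyl)-4-(3,4,5-trimethoxyphenyl)butanoate | OC[C@@H](CC(=O)OC(C)(C)C)Cc1cc(OC)c(OC)c(OC)c1
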